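**Retrosynthetic overview**
1. The target is C2-symmetric: two identical 3-methylquinolizidin-2-ones (numbering in each half: C1 α-CH, C2 C=O, C3 CHMe, N5, C9, C9a; ring A = piperidine, ring B = piperidinone), each joined from C9 through five CH2 groups to C1 of the other half. The CH2 on C1 is β to the ring B ketone, so its bond to the next CH2 of the chain is a conjugate-addition bond, and it occurs twice in symmetry-equivalent form.
2. Cutting both bonds gives one monomer: a 1-methylene-quinolizidin-2-one (acceptor in ring B) whose C9 carries a (CH2)4 chain ending in a redox-active ester (radical donor). The key step is its head-to-tail decarboxylative radical cyclodimerization, which closes the 16-membered ring; base equilibration then sets the four α-keto centers.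
3. Ring B: aza-Michael/Dieckmann annulation on a cis-2,3-disubstituted piperidine, then decarboxylative Mannich methylenation of the Dieckmann β-keto ester.
4. Ring A and the two non-enolizable stereocenters (C9, C9a): auxiliary-directed all-cis hydrogenation of a 2,3,6-trisubstituted pyridine made from 3-bromo-6-fluoro-2-methylpyridine (SNAr, lateral carboxylation, B-alkyl Suzuki coupling).
5. Order of ring formation: pyridine → ring A → ring B → 16-membered ring.

Key step: step 10

Assumption: hydrogen is delivered to the pyridinium face opposite the isopropyl group of the hydrogen-bonded auxiliary; on this model the (S)-auxiliary leads to the (2S,3S)-piperidine, and the antipodal auxiliary would be used if the sense proved opposite.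

**Route**

Step 1
Reactants: 1 3-bromo-6-fluoro-2-methylpyridine; 2 (S)-4-isopropyloxazolidin-2-one
Product: 3 (S)-3-(5-bromo-6-methylpyridin-2-yl)-4-isopropyloxazolidin-2-one
Conditions: NaH, DMF, 0 → 60 °C
Reagents that add atoms: none
Why: Nucleophilic aromatic substitution (SNAr): the sodium salt of the oxazolidinone displaces fluoride at the 2-position of the pyridine, which is activated by the ring nitrogen and the para bromine, while the C–Br bond is untouched under metal-free conditions and the auxiliary stereocenter is not involved.

Step 2
Reactants: 3 (S)-3-(5-bromo-6-methylpyridin-2-yl)-4-isopropyloxazolidin-2-one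
Product: 4 methyl 2-{3-bromo-6-[(S)-4-isopropyl-2-oxooxazolidin-3-yl]pyridin-2-yl}acetate
Conditions: LiN(SiMe3)2 (2.5 equiv), dimethyl carbonate, THF, −20 → 0 °C; AcOH
Reagents that add atoms: dimethyl carbonate, COC(=O)OC
Why: Lateral (picolyl) deprotonation of the 2-methyl group and C-acylation with dimethyl carbonate: the product is more acidic than the starting material and is held as its enolate by the second equivalent of base, which stops the reaction at mono-acylation, and the silylamide does not attack the C–Br bond.

Step 3
Reactants: 4 methyl 2-{3-bromo-6-[(S)-4-isopropyl-2-oxooxazolidin-3-yl]pyridin-2-yl}acetate; 5 tert-butyl pent-4-enoate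
Product: 7 tert-butyl 5-{6-[(S)-4-isopropyl-2-oxooxazolidin-3-yl]-2-(2-methoxy-2-oxoethyl)pyridin-3-yl}pentanoate, via B-alkyl-9-BBN adduct 6 (not isolated)
Conditions: 5, 9-BBN, THF, 0 °C → rt; then 4, Pd(dppf)Cl2 (5 mol%), K3PO4 (aq), DMF, 60 °C
Reagents that add atoms: none
Why: B-alkyl Suzuki–Miyaura coupling: anti-Markovnikov hydroboration of the terminal alkene gives the primary alkylborane, which transmetalates to the arylpalladium bromide formed by oxidative addition of zerovalent palladium into the only C–Br bond, and reductive elimination joins the sp3 and sp2 carbons with both esters and the auxiliary tolerated.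

Step 4
Reactants: 7 tert-butyl 5-{6-[(S)-4-isopropyl-2-oxooxazolidin-3-yl]-2-(2-methoxy-2-oxoethyl)pyridin-3-yl}pentanoate
Product: 10 methyl 2-[(2S,3S)-3-(5-tert-butoxy-5-oxopentyl)piperidin-2-yl]acetate, via piperidine aminal 8 (not isolated), via cyclic imine 9 (not isolated)
Conditions: H2 (100 bar), Pd(OH)2/C, AcOH, 40 °C; then aq K2CO3
Reagents that add atoms: none
Why: Auxiliary-directed heterogeneous hydrogenation of a pyridine: in acetic acid the pyridinium N–H is hydrogen-bonded to the oxazolidinone carbonyl, the coplanar conformer exposes the face opposite the isopropyl group to the catalyst, all hydrogens add to that face so that C2 and C3 of the piperidine are set cis in the (2S,3S) sense, and aminal 8 then ionizes with loss of the auxiliary to imine 9, which is reduced to the ring CH2.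

Step 5
Reactants: 10 methyl 2-[(2S,3S)-3-(5-tert-butoxy-5-oxopentyl)piperidin-2-yl]acetate; 11 methyl methacrylate
Product: 12 methyl 3-[(2S,3S)-3-(5-tert-butoxy-5-oxopentyl)-2-(2-methoxy-2-oxoethyl)piperidin-1-yl]-2-methylpropanoate (both epimers at the CHMe carbon)
Conditions: MeOH, 65 °C (sealed tube)
Reagents that add atoms: none
Why: Aza-Michael addition of the secondary amine to methyl methacrylate in a protic solvent; the new CHMe center forms without control, which is harmless because it becomes an enolizable α-keto center that is equilibrated in step 11.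

Step 6
Reactants: 12 methyl 3-[(2S,3S)-3-(5-tert-butoxy-5-oxopentyl)-2-(2-methoxy-2-oxoethyl)piperidin-1-yl]-2-methylpropanoate
Product: 13 methyl (9S,9aR)-9-(5-tert-butoxy-5-oxopentyl)-3-methyl-2-oxooctahydro-2H-quinolizine-1-carboxylate (keto–enol and epimer mixture at C1 and C3)
Conditions: KOtBu, THF, 0 °C → rt; AcOH
Reagents that add atoms: none
Why: Dieckmann condensation: only the six-membered closure is possible, and only attack of the acetate α-carbon on the propanoate carbonyl gives a β-keto ester that is drained as its stabilized enolate (the regioisomer has a quaternary α-carbon and reverts by retro-Claisen cleavage), while the tert-butyl ester is too hindered to take part.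

Step 7
Reactants: 13 methyl (9S,9aR)-9-(5-tert-butoxy-5-oxopentyl)-3-methyl-2-oxooctahydro-2H-quinolizine-1-carboxylate
Product: 16 tert-butyl 5-[(9S,9aR)-3-methyl-1-methylidene-2-oxooctahydro-2H-quinolizin-9-yl]pentanoate, via β-keto acid 14 (not isolated), via Mannich acid 15 (not isolated)
Conditions: LiOH, THF/H2O, 0 °C; AcOH to pH 5; then aq CH2O, Et2NH, NaOAc, 0 → 45 °C
Reagents that add atoms: formaldehyde, C=O
Why: Saponification of the methyl β-keto ester (the tert-butyl ester resists hydroxide), Mannich reaction of β-keto acid 14 at its doubly activated carbon with the iminium ion from formaldehyde and diethylamine, and decarboxylative elimination of Mannich acid 15 (loss of CO2 and diethylamine), a known decarboxylative methylenation that places the exocyclic alkene at C1 only and forms no stereocenter.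

Step 8
Reactants: 16 tert-butyl 5-[(9S,9aR)-3-methyl-1-methylidene-2-oxooctahydro-2H-quinolizin-9-yl]pentanoate
Product: 17 5-[(9S,9aR)-3-methyl-1-methylidene-2-oxooctahydro-2H-quinolizin-9-yl]pentanoic acid p-toluenesulfonate salt
Conditions: TsOH·H2O (1.0 equiv), CF3CO2H/CH2Cl2, 0 °C → rt; evaporate with toluene
Reagents that add atoms: p-toluenesulfonic acid, Cc1ccc(cc1)S(=O)(=O)O
Why: Acidolysis of the tert-butyl ester by the E1 path (loss of 2-methylpropene), with one equivalent of sulfonic acid so that the product is isolated with the nitrogen protonated, which blocks base-mediated migration of the exocyclic alkene into the ring and retro-Michael opening.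

Step 9
Reactants: 17 5-[(9S,9aR)-3-methyl-1-methylidene-2-oxooctahydro-2H-quinolizin-9-yl]pentanoic acid p-toluenesulfonate salt; 18 N-hydroxyphthalimide
Product: 19 1,3-dioxoisoindolin-2-yl 5-[(9S,9aR)-3-methyl-1-methylidene-2-oxooctahydro-2H-quinolizin-9-yl]pentanoate p-toluenesulfonate salt
Conditions: N,N'-diisopropylcarbodiimide, CH2Cl2, 0 °C → rt
Reagents that add atoms: none
Why: Carbodiimide esterification of the free carboxylic acid with N-hydroxyphthalimide to the redox-active N-(acyloxy)phthalimide; the sulfonate counter-ion cannot be activated by the carbodiimide, and the protonated amine and the enone are spectators.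

Step 10
Reactants: 19 1,3-dioxoisoindolin-2-yl 5-[(9S,9aR)-3-methyl-1-methylidene-2-oxooctahydro-2H-quinolizin-9-yl]pentanoate p-toluenesulfonate salt (two molecules)
Product: 21 sixteen-membered bis-quinolizidinone as a mixture of epimers at the four α-keto carbons, via linear dimer 20 (not isolated)
Conditions: Ru(bpy)3(PF6)2 (2 mol%), diethyl 1,4-dihydro-2,6-dimethylpyridine-3,5-dicarboxylate (syringe pump), CH2Cl2/DMF, 10 mM, blue LEDs, rt; then cold 1 M NaOH
Reagents that add atoms: none
Why: Proposed new method: monovalent ruthenium, formed from excited Ru(bpy)3(PF6)2 and the dihydropyridine, transfers an electron to the N-(acyloxy)phthalimide, which loses phthalimide anion and CO2 to leave a primary alkyl radical at the chain end; this radical adds to the exocyclic CH2 of the 1-methylene-quinolizidin-2-one of a second molecule (Giese addition), the α-keto radical takes a hydrogen atom from the dihydropyridine, and the same events inside linear dimer 20 close the ring. The closest known reaction types are the photoredox decarboxylative Giese macrocyclization of peptide acrylamides and the radical macrocyclization of ω-iodoalkyl enones with a hydride donor; new here is the pairing of one intermolecular and one intramolecular addition in a head-to-tail cyclodimerization. The sixteen-membered ring closes in the 16-endo-trig mode, both alkene carbons of the acceptor ending up in the ring, while rings A and B are already in place. The two new stereocenters (C1 of each ring B) arise by hydrogen-atom delivery to the α-keto radical, expected on the axial face so that the new chain lies equatorial, and because they are enolizable any error is repaired in step 11. The step needs head-to-tail regiochemistry, which is the only pairing open to a monomer with one donor and one acceptor, and it needs cyclic dimer in preference to eight-membered closure within one monomer and to oligomer, which the concentration of about 10 mM is chosen to secure: high enough for the bimolecular addition to outrun the strained bridged closure, low enough for the strain-free sixteen-membered closure to outrun further chain growth. The tosylate salt keeps the nitrogen lone pair from quenching the photocatalyst, from shifting the exocyclic double bond into the ring and from β-elimination.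

Step 11
Reactants: 21 sixteen-membered bis-quinolizidinone as a mixture of epimers at the four α-keto carbons
Product: 22 target CNP0268544.6
Conditions: DBU, toluene, rt → 40 °C
Reagents that add atoms: none
Why: Base-mediated epimerization through the ketone enolates (thermodynamic control): in each trans-fused quinolizidinone the C3 methyl and the C1 chain settle equatorial, which is the configuration of the target, while C9 and C9a are not enolizable and stay as set in step 4, and the aprotic amidine base avoids the protonated-amine pathway needed for retro-Michael or retro-Mannich opening.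

**Compound list**
1 | 3-bromo-6-fluoro-2-methylpyridine | Cc1nc(F)ccc1Br | starting material
2 | (S)-4-isopropyloxazolidin-2-one | CC(C)[C@H]1COC(=O)N1 | starting material
3 | (S)-3-(5-bromo-6-methylpyridin-2-yl)-4-isopropyloxazolidin-2-one | CC(C)[C@H]1COC(=O)N1c1ccc(Br)c(C)n1 | intermediate
4 | methyl 2-{3-bromo-6-[(S)-4-isopropyl-2-oxooxazolidin-3-yl]pyridin-2-yl}acetate | CC(C)[C@H]1COC(=O)N1c1ccc(Br)c(CC(=O)OC)n1 | intermediate
5 | tert-butyl pent-4-enoate | C=CCCC(=O)OC(C)(C)C | starting material
6 | tert-butyl 5-(9-borabicyclo[3.3.1]nonan-9-yl)pentanoate (formed in the flask) | CC(C)(C)OC(=O)CCCCB1C2CCCC1CCC2 | intermediate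
7 | tert-butyl 5-{6-[(S)-4-isopropyl-2-oxooxazolidin-3-yl]-2-(2-methoxy-2-oxoethyl)pyridin-3-yl}pentanoate | CC(C)[C@H]1COC(=O)N1c1ccc(CCCCC(=O)OC(C)(C)C)c(CC(=O)OC)n1 | intermediate
8 | tert-butyl 5-{(2S,3S,6R)-6-[(S)-4-isopropyl-2-oxooxazolidin-3-yl]-2-(2-methoxy-2-oxoethyl)piperidin-3-yl}pentanoate (all-cis aminal, formed in the flask) | COC(=O)C[C@@H]1N[C@H](N2C(=O)OC[C@@H]2C(C)C)CC[C@@H]1CCCCC(=O)OC(C)(C)C | intermediate
9 | tert-butyl 5-[(2S,3S)-2-(2-methoxy-2-oxoethyl)-2,3,4,5-tetrahydropyridin-3-yl]pentanoate (formed in the flask) | COC(=O)C[C@@H]1N=CCC[C@@H]1CCCCC(=O)OC(C)(C)C | intermediate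
10 | methyl 2-[(2S,3S)-3-(5-tert-butoxy-5-oxopentyl)piperidin-2-yl]acetate | COC(=O)C[C@@H]1NCCC[C@@H]1CCCCC(=O)OC(C)(C)C | intermediate
11 | methyl methacrylate | C=C(C)C(=O)OC | starting material
12 | methyl 3-[(2S,3S)-3-(5-tert-butoxy-5-oxopentyl)-2-(2-methoxy-2-oxoethyl)piperidin-1-yl]-2-methylpropanoate (both epimers at CHMe) | COC(=O)C[C@@H]1N(CC(C)C(=O)OC)CCC[C@@H]1CCCCC(=O)OC(C)(C)C | intermediate
13 | methyl (9S,9aR)-9-(5-tert-butoxy-5-oxopentyl)-3-methyl-2-oxooctahydro-2H-quinolizine-1-carboxylate (C1 and C3 not fixed) | CC1CN2CCC[C@H](CCCCC(=O)OC(C)(C)C)[C@@H]2C(C(=O)OC)C1=O | intermediate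
14 | (9S,9aR)-9-(5-tert-butoxy-5-oxopentyl)-3-methyl-2-oxooctahydro-2H-quinolizine-1-carboxylic acid (formed in the flask) | CC1CN2CCC[C@H](CCCCC(=O)OC(C)(C)C)[C@@H]2C(C(=O)O)C1=O | intermediate
15 | (9S,9aR)-9-(5-tert-butoxy-5-oxopentyl)-1-[(diethylamino)methyl]-3-methyl-2-oxooctahydro-2H-quinolizine-1-carboxylic acid (formed in the flask) | CC1CN2CCC[C@H](CCCCC(=O)OC(C)(C)C)[C@@H]2C(CN(CC)CC)(C(=O)O)C1=O | intermediate
16 | tert-butyl 5-[(9S,9aR)-3-methyl-1-methylidene-2-oxooctahydro-2H-quinolizin-9-yl]pentanoate (C3 not fixed) | CC1CN2CCC[C@H](CCCCC(=O)OC(C)(C)C)[C@@H]2C(=C)C1=O | intermediate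
17 | 5-[(9S,9aR)-3-methyl-1-methylidene-2-oxooctahydro-2H-quinolizin-9-yl]pentanoic acid p-toluenesulfonate salt | CC1CN2CCC[C@H](CCCCC(=O)O)[C@@H]2C(=C)C1=O.Cc1ccc(cc1)S(=O)(=O)O | intermediate
18 | N-hydroxyphthalimide | O=C1c2ccccc2C(=O)N1O | starting material
19 | 1,3-dioxoisoindolin-2-yl 5-[(9S,9aR)-3-methyl-1-methylidene-2-oxooctahydro-2H-quinolizin-9-yl]pentanoate p-toluenesulfonate salt | CC1CN2CCC[C@H](CCCCC(=O)ON3C(=O)c4ccccc4C3=O)[C@@H]2C(=C)C1=O.Cc1ccc(cc1)S(=O)(=O)O | intermediate
20 | linear head-to-tail dimer, bis-tosylate: the C9 chain of an enone unit is bonded to the CH2 on C1 of a second unit that still carries the N-(acyloxy)phthalimide; C9 S and C9a R in both units (formed in the flask) | CC1CN2CCC[C@H](CCCCCC3C(=O)C(C)CN4CCC[C@H](CCCCC(=O)ON5C(=O)c6ccccc6C5=O)[C@H]34)[C@@H]2C(=C)C1=O.Cc1ccc(cc1)S(=O)(=O)O.Cc1ccc(cc1)S(=O)(=O)O | intermediate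
21 | sixteen-membered bis-quinolizidinone, target constitution with C9 and C9a of both halves set, the four α-keto carbons not fixed | CC1CN2CCC[C@@H]3CCCCCC4C(=O)C(C)CN5CCC[C@H](CCCCCC(C1=O)[C@@H]32)[C@H]45 | intermediate
22 | target CNP0268544.6 (C2-symmetric bis-quinolizidinone, all α-keto substituents equatorial) | C[C@H]1CN2CCC[C@@H]3CCCCC[C@H]4C(=O)[C@@H](C)CN5CCC[C@H](CCCCC[C@@H](C1=O)[C@@H]32)[C@H]45 | target

**Step count and risks**
Total step count: 11. Longest linear sequence: 11 steps (from 1 to 22).

Most likely to fail:

1. Step 10 (proposed new method). Chain growth to linear and larger cyclic oligomers, eight-membered closure within one monomer, and premature hydrogen-atom capture by the chain-end radical may all outrun the sixteen-membered closure.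
Fallback: the two C–C bonds are made one after the other by known intermolecular and intramolecular Giese additions. Setting out from 13, the tert-butyl ester is cleaved as in step 8 to the keto ester acid tosylate F1, which is esterified as in step 9 to its N-(acyloxy)phthalimide tosylate F2, a radical donor without an acceptor. F2 and an excess of enone acid 17 (an acceptor without a donor) are coupled at about 0.2 M under the photoredox conditions of step 10 to give the linear keto ester acid F3. The protocol of step 7 then converts the β-keto ester of F3 into the exocyclic enone of the linear enone acid F4. Salt formation with TsOH and esterification as in step 9 give 20, here isolated as its bis-tosylate, and its intramolecular Giese addition at about 1 mM, a radical macrocyclization of a known type, comes back to the route at 21.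

2. Step 7. Retro-Claisen ring opening during saponification, decarboxylation before the Mannich reaction has taken place, and migration of the exocyclic double bond into ring B may each divert the material.
Fallback: setting out from 13, saponification and warming of acid 14 give the ketone F5. LiN(iPr)2 in THF at −78 °C forms the kinetic enolate at the C1 methylene, and dimethyl(methylidene)ammonium iodide gives the Mannich base F6. MeI in Et2O quaternizes the unhindered dimethylamino group to the ammonium iodide F7, and aq NaHCO3/CH2Cl2 eliminates trimethylamine, which comes back to the route at 16.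

3. Step 4. Facial control may be eroded if the pyridinium N–H hydrogen-bonds to the side-chain ester in place of the auxiliary carbonyl, or if partly reduced enamino ester intermediates leave the catalyst and are reduced later from either face, giving material of low enantiomeric purity or trans isomer.
Fallback: setting out from 7, hydrogenation over PtO2 in AcOH gives cis-10 without reliance on the auxiliary. Crystallization of its salt with di-O-p-toluoyltartaric acid (whichever enantiomer gives the less soluble salt of the (2S,3S)-amine), the diastereomeric salt F8, and liberation with aq K2CO3 come back to the route at 10.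

**Further compounds**
F1 | step 10 | 5-[(9S,9aR)-1-(methoxycarbonyl)-3-methyl-2-oxooctahydro-2H-quinolizin-9-yl]pentanoic acid p-toluenesulfonate salt | CC1CN2CCC[C@H](CCCCC(=O)O)[C@@H]2C(C(=O)OC)C1=O.Cc1ccc(cc1)S(=O)(=O)O
F2 | step 10 | 1,3-dioxoisoindolin-2-yl 5-[(9S,9aR)-1-(methoxycarbonyl)-3-methyl-2-oxooctahydro-2H-quinolizin-9-yl]pentanoate p-toluenesulfonate salt | CC1CN2CCC[C@H](CCCCC(=O)ON3C(=O)c4ccccc4C3=O)[C@@H]2C(C(=O)OC)C1=O.Cc1ccc(cc1)S(=O)(=O)O
F3 | step 10 | linear keto ester acid: the C9 chain of a 1-(methoxycarbonyl)quinolizidin-2-one unit bonded to the CH2 on C1 of a second unit that carries the 4-carboxybutyl chain at C9 | CC1CN2CCC[C@H](CCCCCC3C(=O)C(C)CN4CCC[C@H](CCCCC(=O)O)[C@H]34)[C@@H]2C(C(=O)OC)C1=O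
F4 | step 10 | linear enone acid: as F3 with the 1-(methoxycarbonyl) group replaced by an exocyclic 1-methylidene group | CC1CN2CCC[C@H](CCCCCC3C(=O)C(C)CN4CCC[C@H](CCCCC(=O)O)[C@H]34)[C@@H]2C(=C)C1=O
F5 | step 7 | tert-butyl 5-[(9S,9aS)-3-methyl-2-oxooctahydro-2H-quinolizin-9-yl]pentanoate | CC1CN2CCC[C@H](CCCCC(=O)OC(C)(C)C)[C@@H]2CC1=O
F6 | step 7 | tert-butyl 5-[(9S,9aR)-1-[(dimethylamino)methyl]-3-methyl-2-oxooctahydro-2H-quinolizin-9-yl]pentanoate | CC1CN2CCC[C@H](CCCCC(=O)OC(C)(C)C)[C@@H]2C(CN(C)C)C1=O
F7 | step 7 | {(9S,9aR)-9-(5-tert-butoxy-5-oxopentyl)-3-methyl-2-oxooctahydro-2H-quinolizin-1-yl}methyl-trimethylammonium iodide | CC1CN2CCC[C@H](CCCCC(=O)OC(C)(C)C)[C@@H]2C(C[N+](C)(C)C)C1=O.[I-]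
F8 | step 4 | salt of 10 with di-O-p-toluoyltartaric acid (one enantiomer; acid stereocenters left unspecified in the SMILES) | COC(=O)C[C@@H]1NCCC[C@@H]1CCCCC(=O)OC(C)(C)C.OC(=O)C(OC(=O)c1ccc(C)cc1)C(OC(=O)c1ccc(C)cc1)C(O)=O
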